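**Plan**

- Retrosynthesis cuts, in this order: the acetate C(=O)–O bond at C4'; the C4'–O bond, traced back to a C4'–H bond of the plain geranyl ether; the O4–C1' ether bond; and the O1–C2 and C2–C3 bonds of the pyranone.
- Forward: pyranone ring B is closed onto the preformed benzene ring A, the C10 chain is joined at O4 by Mitsunobu etherification, C4' is hydroxylated by an engineered P450 monooxygenase, and the alcohol is acetylated. No further ring is formed.
- Enabling feature: without the acetoxy group the chain is an unfunctionalised geranyl ether in which C4' is an allylic CH2 next to the C2'=C3' alkene. The planar benzopyranone (rings A and B, with the 5-methyl group) is a rigid aromatic handle by which an enzyme pocket can hold that one CH2 over the heme iron.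
- Stereochemistry: the single stereocentre (C4', R) is set by the enzyme, which removes the pro-R hydrogen and returns OH to the same face. The 2'E alkene comes from geraniol and is never disturbed.

Key step: step 3

Remark: chain atoms are numbered C1' (OCH2) to C8', with C4' the oxygenated carbon. It is assumed that a P450 BM3 variant with the required C4' and pro-R selectivity can be obtained by screening substrate-channel mutants (positions 47, 51, 78, 82, 87, 328) and directed evolution.

**Route**

Step 1
Reactants: 1 1-(2-hydroxy-6-methylphenyl)ethanone; 2 diethyl carbonate
Product: 4 4-hydroxy-5-methylcoumarin, via keto ester 3 (not isolated)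
Conditions: NaH (3.5 equiv), 2 (3 equiv), toluene, 0 °C to 110 °C; then aq. HCl to pH 2
Reagents that add atoms: none
Why: Crossed Claisen condensation of the ketone enolate of the sodium phenoxide with diethyl carbonate should give β-keto ester 3, whose phenoxide closes pyranone ring B by lactonisation with loss of ethoxide (the standard diethyl carbonate route from 2-hydroxyacetophenones to 4-hydroxycoumarins); no stereocentre is formed.

Step 2
Reactants: 4 4-hydroxy-5-methylcoumarin; 5 geraniol
Product: 6 4-geranyloxy-5-methylcoumarin (4-{[(2E)-3,7-dimethylocta-2,6-dien-1-yl]oxy}-5-methyl-2H-chromen-2-one)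
Conditions: PPh3, DIAD, THF, 0 °C to rt; concentrate below 35 °C
Reagents that add atoms: none
Why: Mitsunobu etherification, in which the acidic vinylogous acid 4 (pKa about 4) protonates the betaine and its O4 anion displaces the oxyphosphonium group at the primary allylic carbon C1' by SN2, so the 2'E alkene of geraniol is carried over unchanged and O4-alkylation, the usual outcome for 4-hydroxycoumarins under these conditions, should dominate.

Step 3
Reactants: 6 4-geranyloxy-5-methylcoumarin
Product: 7 4-{[(2E,4R)-4-hydroxy-3,7-dimethylocta-2,6-dien-1-yl]oxy}-5-methylcoumarin
Conditions: engineered cytochrome P450 BM3 (CYP102A1) variant (E. coli lysate), NADP+ (cat.), glucose dehydrogenase, D-glucose, O2 (air), catalase, KH2PO4/K2HPO4 buffer pH 8.0, DMSO (5% v/v), 25 °C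
Reagents that add atoms: dioxygen, O=O
Why: Proposed new method: the ferryl-oxo porphyrin radical cation of the heme (iron formally tetravalent) abstracts the pro-R hydrogen atom of the allylic C4' methylene of 6, and the hydroxyl then held on iron rebounds onto C4' of the C2'–C3'–C4' allyl radical on the face from which the hydrogen left, returning the heme to trivalent iron and forming the C4'–O bond with retention. The closest known reaction type is the regio- and enantioselective allylic hydroxylation of terpenoids (geranylacetone, farnesol-type chains, ionones, valencene) by engineered P450 BM3 variants, together with the plant P450 enzymes that hydroxylate prenyl chains of coumarins; what is new is an enzyme tuned to this ether, which would have to come from screening and directed evolution. No ring is closed or opened in this step. The new stereocentre C4' (R) is controlled only by the chiral active site, which decides which of the two enantiotopic C4' hydrogens lies within reach of the iron-oxo unit and keeps the short-lived radical from turning before rebound. The step needs site selectivity for C4' over C5', the three allylic methyl groups, C1' (whose oxidation would cleave the ether), rebound at C2' and epoxidation of either alkene; the substrate helps because the C4'–H bonds are allylic to the C2'=C3' alkene and therefore weak, and because the planar benzopyranone with its lactone carbonyl can stack and hydrogen-bond near the channel entrance like the head group of a fatty acid, fixing how far the C10 tail reaches towards the iron. Non-enzymatic oxidants do not discriminate in this way (SeO2 goes to the terminal E-methyl group, peracids to the 6',7'-alkene), which is why the selectivity is assigned to a binding pocket.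

Step 4
Reactants: 7 4-{[(2E,4R)-4-hydroxy-3,7-dimethylocta-2,6-dien-1-yl]oxy}-5-methylcoumarin
Product: 8 (2E,4R)-3,7-dimethyl-1-[(5-methyl-2-oxo-2H-chromen-4-yl)oxy]octa-2,6-dien-4-yl acetate (the target)
Conditions: Ac2O, pyridine, DMAP (cat.), CH2Cl2, 0 °C to rt
Reagents that add atoms: acetic anhydride, CC(=O)OC(C)=O
Why: DMAP-catalysed O-acylation (nucleophilic catalysis through the N-acetylpyridinium ion) of the secondary allylic alcohol acylates oxygen without breaking the C4'–O bond, so the R configuration is retained, and the lactone, the enol ether and both alkenes should be inert under these mild conditions.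

**Compound list**

1 | 1-(2-hydroxy-6-methylphenyl)ethanone | CC(=O)c1c(C)cccc1O | starting material
2 | diethyl carbonate | CCOC(=O)OCC | starting material
3 | ethyl 3-(2-hydroxy-6-methylphenyl)-3-oxopropanoate (present as its sodium salt) | CCOC(=O)CC(=O)c1c(C)cccc1O | intermediate (not isolated)
4 | 4-hydroxy-5-methylcoumarin (4-hydroxy-5-methyl-2H-chromen-2-one) | Cc1cccc2oc(=O)cc(O)c12 | intermediate
5 | geraniol ((2E)-3,7-dimethylocta-2,6-dien-1-ol) | CC(C)=CCC/C(C)=C/CO | starting material
6 | 4-geranyloxy-5-methylcoumarin (4-{[(2E)-3,7-dimethylocta-2,6-dien-1-yl]oxy}-5-methyl-2H-chromen-2-one) | CC(C)=CCC/C(C)=C/COc1cc(=O)oc2cccc(C)c12 | intermediate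
7 | 4-{[(2E,4R)-4-hydroxy-3,7-dimethylocta-2,6-dien-1-yl]oxy}-5-methyl-2H-chromen-2-one | O[C@H](CC=C(C)C)/C(C)=C/COc1cc(=O)oc2cccc(C)c12 | intermediate
8 | (2E,4R)-3,7-dimethyl-1-[(5-methyl-2-oxo-2H-chromen-4-yl)oxy]octa-2,6-dien-4-yl acetate (CNP0217379.1) | CC(=O)O[C@H](CC=C(C)C)/C(C)=C/COc1cc(=O)oc2cccc(C)c12 | target

**Step count and risks**

Total steps: 4. Longest linear sequence: 4 steps (1 to 4 to 6 to 7 to 8); geraniol 5 enters in step 2.

Steps most likely to fail:

1. Step 3 (enzymatic hydroxylation). No variant may reach useful site selectivity or enantioselectivity. Oxidation may drift to C1' (with loss of the chain as the hemiacetal collapses), to C5', to the terminal methyl groups or to epoxidation. Turnover may also stay low because the poorly soluble substrate uncouples the enzyme. The fallback uses known chemistry, sets out from 4 and returns at 7; it builds the stereocentre by C–C bond formation instead of C–H oxidation.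
   - Mitsunobu etherification of 4 with 3-methylbut-2-en-1-ol (PPh3, DIAD, THF) should give 5-methyl-4-[(3-methylbut-2-en-1-yl)oxy]coumarin F1.
   - Riley oxidation with SeO2 in dioxane at 80 °C should convert the E-methyl group into the aldehyde (2E)-2-methyl-4-[(5-methyl-2-oxo-2H-chromen-4-yl)oxy]but-2-enal F2.
   - Brown allylation with (+)-B-allyldiisopinocampheylborane (from (+)-Ipc2BOMe, itself derived from (−)-α-pinene, and allylMgBr; Et2O, −78 °C, ethanolamine work-up) follows. This is the reagent enantiomer that converts benzaldehyde into (R)-1-phenylbut-3-en-1-ol. It should add to the same face here and give 4-{[(2E,4R)-4-hydroxy-3-methylhepta-2,6-dien-1-yl]oxy}-5-methylcoumarin F3.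
   - Cross-metathesis of the terminal alkene with 2-methylbut-2-ene (second-generation Grubbs catalyst, CH2Cl2, 40 °C) should install the trisubstituted chain end and give 7, from which step 4 follows.

2. Step 2 (Mitsunobu etherification). Alkylation may occur at the lactone carbonyl oxygen (giving the 2-alkoxychromone isomer), at C3, or at the tertiary end of the allyl system (SN2'). The peri 5-methyl group may slow attack by O4, and the allyl vinyl ether may undergo Claisen rearrangement if warmed during purification. The fallback sets out from 4 and returns at 6 with reversed polarity, the coumarin acting as the electrophile. POCl3 with BnEt3NCl in MeCN at 80 °C should convert 4 into 4-chloro-5-methylcoumarin F4. Sodium geranoxide (5, NaH, THF, 0 °C) should then displace chloride at C4 by addition–elimination to give 6. Only C4 carries a leaving group, so O- versus C-alkylation no longer arises and the allyl system of geraniol is never activated.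

3. Step 1 (coumarin annulation). Intermolecular C-acylation of the enolate of the hindered, doubly ortho-substituted ketone may be slow, so that the reaction stalls at O-acylation or turns to aldol self-condensation. The fallback sets out from 1 and returns at 4 by making the acylation intramolecular. Ethyl chloroformate and pyridine in CH2Cl2 at 0 °C should give 2-acetyl-3-methylphenyl ethyl carbonate F5. KOtBu in THF (0 °C to rt) should then induce a Baker–Venkataraman-type O-to-C shift of the ethoxycarbonyl group onto the ketone enolate to give 3, which lactonises to 4 on acidic work-up.

Further compounds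
F1 | step 3 | 5-methyl-4-[(3-methylbut-2-en-1-yl)oxy]coumarin | CC(C)=CCOc1cc(=O)oc2cccc(C)c12
F2 | step 3 | (2E)-2-methyl-4-[(5-methyl-2-oxo-2H-chromen-4-yl)oxy]but-2-enal | O=C/C(C)=C/COc1cc(=O)oc2cccc(C)c12
F3 | step 3 | 4-{[(2E,4R)-4-hydroxy-3-methylhepta-2,6-dien-1-yl]oxy}-5-methylcoumarin | O[C@H](CC=C)/C(C)=C/COc1cc(=O)oc2cccc(C)c12
F4 | step 2 | 4-chloro-5-methylcoumarin | Cc1cccc2oc(=O)cc(Cl)c12
F5 | step 1 | 2-acetyl-3-methylphenyl ethyl carbonate | CCOC(=O)Oc1cccc(C)c1C(C)=O
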